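The route rests on the hidden mirror plane through C9 of the ansa chain. Carbinol carbons C7/C11 and methyl-bearing carbons C6/C12 and C8/C10 are pairwise mirror images. Only the C1–C5 dienamide with its naphthoquinone on one side and the 2,8-dioxabicyclo[3.2.1]octane ketal (1,3-dioxane ring O–C11–C12–C13–O–C16, oxolane ring C13–C16) on the other break it. A single two-directional (E)-crotylboration of a meso dialdehyde therefore makes C6–C7 and C11–C12 and fixes C6, C7, C11 and C12 together. Its precursor is anti,anti-3-silyloxy-2,4-dimethylpentanedial (C7–C11), four steps from methacrolein. A lipase later distinguishes the ends, and a Stille coupling at C3–C4 joins chain and arene.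

Key step: step 5

Numbering: chain atoms run from C1 (amide carbonyl) to C17 (ketal methyl). Arene atoms are primed: C1' and C4' become the quinone carbonyls, N sits on C2', the carboxyl on C5', oxygen on C6' and C8', and methyl on C7'.
Remark on the skeleton: the two terminal CH2 groups of diene 10 are C4 and C14, so 10 spans C4–C14. Both are cut off in step 7. C4 returns from CHI3 (step 10) and C14 from 19 (step 13).
Assumption: the lipase acetylates the hydroxymethyl group at C13, because C12 is spatially analogous to an (S)-2-methylalkan-1-ol, the enantiomer that Pseudomonas lipases acylate faster by the empirical rule for primary alcohols.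

Step 1
Reactants: 1 methacrolein; 2 isopropenylmagnesium bromide
Product: 3 2,4-dimethylpenta-1,4-dien-3-ol
Conditions: THF, -78 to 0 °C; then H2O
Reagents that add atoms: none
Why: Grignard 1,2-addition to the enal carbonyl outruns conjugate addition in the cold and gives the symmetric bis-allylic alcohol, whose carbinol carbon (C9) is not yet a stereocentre.

Step 2
Reactants: 3 2,4-dimethylpenta-1,4-dien-3-ol
Product: 4 3-(tert-butyldimethylsilyloxy)-2,4-dimethylpenta-1,4-diene
Conditions: TBSCl, imidazole, DMF, rt
Reagents that add atoms: tert-butyldimethylsilyl chloride CC(C)(C)[Si](C)(C)Cl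
Why: Imidazole-promoted silyl ether formation; the bulky, non-chelating TBS group is chosen because it later makes the C9 branch the large substituent in both Felkin–Anh events and lasts until step 14.

Step 3
Reactants: 4 3-(tert-butyldimethylsilyloxy)-2,4-dimethylpenta-1,4-diene
Product: 6 meso anti,anti-3-(tert-butyldimethylsilyloxy)-2,4-dimethylpentane-1,5-diol (C7–C11), via bis(9-BBN) adduct 5 (not isolated)
Conditions: 9-BBN (2.5 equiv), THF, 0 °C to rt; then NaOH, H2O2, 0 °C
Reagents that add atoms: 9-borabicyclo[3.3.1]nonane B1C2CCCC1CCC2 (stays in 5 only); hydrogen peroxide OO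
Why: Double hydroboration–oxidation of a 1,1-disubstituted allylic ether: in the conformer of least allylic strain the bulky borane attacks each alkene anti to the other carbon branch, so C8 and C10 are both set anti to C9–O; the major product is therefore the meso diol, and the chiral anti,syn isomer is removed by chromatography.

Step 4
Reactants: 6 meso anti,anti-3-(tert-butyldimethylsilyloxy)-2,4-dimethylpentane-1,5-diol
Product: 7 meso anti,anti-3-(tert-butyldimethylsilyloxy)-2,4-dimethylpentanedial (C7–C11 dialdehyde)
Conditions: (COCl)2, DMSO, CH2Cl2, -78 °C; Et3N, -78 to -20 °C; crude product used at once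
Reagents that add atoms: none
Why: Swern oxidation stops at the aldehyde, and the short cold amine treatment plus direct use of the crude dialdehyde protects the epimerisable centres C8 and C10 and the β-silyloxy group.

Step 5
Reactants: 7 meso C7–C11 dialdehyde; 8 (E)-crotylboronic acid pinacol ester
Product: 10 meso 6-(tert-butyldimethylsilyloxy)-3,5,7,9-tetramethylundeca-1,10-diene-4,8-diol (C4–C14 heptad diene diol; chain relations 6,7-anti 7,8-syn 8,9-anti 9,10-anti 10,11-syn 11,12-anti), via bis(pinacol borate) 9 (not isolated)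
Conditions: 8 (3 equiv), 4 Å molecular sieves, toluene, 0 °C to rt; then H2O
Reagents that add atoms: none
Why: Each formyl oxygen binds the boron of 8 and the crotyl group is transferred with allylic transposition through a closed six-membered chair (Zimmerman–Traxler type), the closest known reaction being the uncatalysed allylboration of aldehydes run in two directions on a meso dialdehyde; no ring is closed and the O–B bonds of 9 are hydrolysed on work-up. The E geometry of 8 puts the crotyl methyl group equatorial in the chair, so C6 is set anti to C7–OH and C12 anti to C11–OH. C7 and C11 are set by the neighbouring methyl centres C8 and C10: in the Felkin–Anh rotamer the bulky C9 silyloxy branch stands anti to the forming bond and only a C–H bond faces the crotyl methyl group, so this chair is free of syn-pentane strain and gives C7–OH syn to C8–CH3 and C11–OH syn to C10–CH3. Because the two formyl groups are enantiotopic and 8 is achiral, the two additions are mirror images of each other and 10 is meso. The step needs aldehyde-face selectivity at both ends and complete double addition: the first is secured by the large non-chelating TBS ether on C9, the second by excess 8 and molecular sieves, which keep the first C–O–B link intact so that no δ-hydroxy aldehyde can close to a lactol. A wrong addition at one terminus produces a chiral diastereomer of 10, which chromatography removes at this stage.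

Step 6
Reactants: 10 meso C4–C14 heptad diene diol
Product: 11 meso 4,6,8-tris(tert-butyldimethylsilyloxy)-3,5,7,9-tetramethylundeca-1,10-diene
Conditions: TBSOTf, 2,6-lutidine, CH2Cl2, 0 °C
Reagents that add atoms: tert-butyldimethylsilyl triflate CC(C)(C)[Si](C)(C)OS(=O)(=O)C(F)(F)F
Why: Silyl triflate with a hindered pyridine base silylates even flanked secondary alcohols (silyl ether formation), and identical groups on O7, O9 and O11 keep the compound meso and leave together in step 14.

Step 7
Reactants: 11 meso tris-TBS diene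
Product: 13 meso 3,5,7-tris(tert-butyldimethylsilyloxy)-2,4,6,8-tetramethylnonane-1,9-diol (C5–C13), via C5/C13 dialdehyde 12 (not isolated)
Conditions: O3, CH2Cl2, -78 °C; PPh3; then NaBH4, MeOH, 0 °C
Reagents that add atoms: ozone [O-][O+]=O
Why: Ozonolysis with reductive work-up cleaves the two vinyl groups, the only oxidisable sites, and immediate borohydride reduction leaves the α-branched dialdehyde no time to epimerise at C6 or C12.

Step 8
Reactants: 13 meso C5–C13 diol
Product: 14 C5 alcohol C13 acetate (9-hydroxy-3,5,7-tris(tert-butyldimethylsilyloxy)-2,4,6,8-tetramethylnonyl acetate; single enantiomer; C6–C12 as in the target)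
Conditions: lipase from Pseudomonas fluorescens, vinyl acetate, tBuOMe, 30 °C
Reagents that add atoms: vinyl acetate C=COC(C)=O
Why: Lipase-catalysed irreversible transesterification, a known desymmetrisation of meso 2-methyl-branched primary diols of the polypropionate class: the chiral acyl-enzyme acetylates the enantiotopic CH2OH next to C12 faster, which creates no new centre but fixes the absolute configuration of C6–C12, and any wrong-end monoacetate is drained faster into the meso diacetate, which sharpens the enantiopurity.

Step 9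
Reactants: 14 C5 alcohol C13 acetate
Product: 15 C5 aldehyde C13 acetate
Conditions: Dess–Martin periodinane, CH2Cl2, 0 °C to rt
Reagents that add atoms: none
Why: Dess–Martin oxidation is mild and nearly neutral, so the α-methyl centre C6, the acetate and the silyl ethers are untouched.

Step 10
Reactants: 15 C5 aldehyde C13 acetate
Product: 16 (4E)-C4 iodoalkene C13 acetate
Conditions: CrCl2, CHI3, THF/1,4-dioxane, 0 °C to rt
Reagents that add atoms: iodoform C(I)(I)I
Why: Takai olefination: the geminal dichromium species from CHI3 adds to the aldehyde and eliminates from the less crowded adduct to give the E iodoalkene (C4=C5), and the non-basic medium spares C6, the acetate and the silyl ethers.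

Step 11
Reactants: 16 (4E)-C4 iodoalkene C13 acetate
Product: 17 (4E)-C4 iodoalkene C13 alcohol
Conditions: iBu2AlH, CH2Cl2, -78 °C; aq. Rochelle salt
Reagents that add atoms: none
Why: Reductive ester cleavage in the cold avoids the basic conditions that could move a TBS group from O11 to O13, and the iodoalkene is inert to the hydride.

Step 12
Reactants: 17 (4E)-C4 iodoalkene C13 alcohol
Product: 18 (4E)-C4 iodoalkene C13 aldehyde
Conditions: Dess–Martin periodinane, CH2Cl2, 0 °C to rt
Reagents that add atoms: none
Why: Dess–Martin oxidation as in step 9 gives the aldehyde without epimerising C12 or eliminating the C11 silyloxy group.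

Step 13
Reactants: 18 (4E)-C4 iodoalkene C13 aldehyde; 19 2-(2-bromoethyl)-2-methyl-1,3-dioxolane
Product: 21 (13S)-C13 carbinol bearing the C16 dioxolane (C4–C17 chain; O7 O9 O11 as TBS ethers), via Grignard reagent 20 (not isolated)
Conditions: 19, Mg, THF, rt; then 18, THF, -78 °C; then H2O
Reagents that add atoms: magnesium [Mg] (stays in 20 only)
Why: Grignard addition under Felkin–Anh control: with the non-chelating C11 silyl ether the C11 branch stands anti to the nucleophile, so attack past C12–H sets C13–OH syn to C12–CH3, a sense reinforced by the 1,3-anti effect of the polar C11–O bond in this anti-configured aldehyde; at -78 °C the iodoalkene does not exchange, and the minor C13 epimer is separable.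

Step 14
Reactants: 21 (13S)-C13 carbinol bearing the C16 dioxolane
Product: 22 (4E)-C4 iodoalkene C7,C9-diol with the 2,8-dioxabicyclo[3.2.1]octane ketal (6S,7S,8R,9R,10R,11S,12R,13S,16S)
Conditions: 48% aq. HF, MeCN, 0 °C to rt
Reagents that add atoms: none
Why: Acidic fluoride desilylation followed by transketalisation: once O11 and O13 are free the dioxolane is exchanged intramolecularly for the thermodynamically preferred bicyclic ketal (oxolane closed by O13, 1,3-dioxane closed by O11, with the C10 branch, C12–CH3 and C17 all equatorial); C16 is fixed by the bridge geometry, and O7 and O9 could only form medium rings.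

Step 15
Reactants: 23 propargyl alcohol; 24 methylmagnesium bromide
Product: 26 (Z)-3-iodo-2-methylprop-2-en-1-ol, via alkenylmagnesium alkoxide 25 (not isolated)
Conditions: 24 (3 equiv), CuI (10 mol %), THF, -10 °C to rt; then I2, 0 °C; then H2O
Reagents that add atoms: iodine II
Why: Copper-catalysed carbomagnesiation of the propargylic alkoxide puts methyl on C2 and magnesium on C3 in an anti sense because the alkenylmagnesium is held in a five-membered chelate by the alkoxide, and iodinolysis with retention gives the Z iodoalkene that encodes the C2=C3 geometry.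

Step 16
Reactants: 26 (Z)-3-iodo-2-methylprop-2-en-1-ol
Product: 27 (Z)-3-iodo-2-methylprop-2-enoic acid
Conditions: TEMPO (cat.), PhI(OAc)2, MeCN/H2O, rt
Reagents that add atoms: water O
Why: Nitroxyl-catalysed oxidation takes the allylic alcohol through the aldehyde hydrate to the acid under nearly neutral conditions that avoid Z to E isomerisation and leave the C–I bond alone.

Step 17
Reactants: 28 methyl 2-methyl-3-oxobutanoate
Product: 29 methyl 2-methyl-3-(trimethylsilyloxy)but-2-enoate (E/Z mixture)
Conditions: Me3SiCl, Et3N, toluene, rt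
Reagents that add atoms: chlorotrimethylsilane C[Si](C)(C)Cl
Why: O-silylation of the enol form of a β-keto ester (silyl enol ether formation) is a standard first stage towards bis(silyloxy)dienes.

Step 18
Reactants: 29 methyl 2-methyl-3-(trimethylsilyloxy)but-2-enoate
Product: 30 1-methoxy-2-methyl-1,3-bis(trimethylsilyloxy)buta-1,3-diene
Conditions: LDA, THF, -78 °C; Me3SiCl, -78 to 0 °C
Reagents that add atoms: chlorotrimethylsilane C[Si](C)(C)Cl
Why: Kinetic γ-deprotonation of the vinylogous ester and O-silylation of the dienolate give the electron-rich ketene acetal diene (silyl ketene acetal formation).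

Step 19
Reactants: 30 1-methoxy-2-methyl-1,3-bis(trimethylsilyloxy)buta-1,3-diene; 31 2,6-dichloro-1,4-benzoquinone
Product: 33 2-chloro-6,8-dihydroxy-7-methylnaphthalene-1,4-dione, via Diels–Alder adduct 32 (not isolated)
Conditions: CH2Cl2, -78 °C to rt; then 1 M HCl, THF, rt
Reagents that add atoms: none
Why: Regioselective Diels–Alder reaction of a 1,1,3-trioxygenated diene with a haloquinone: the nucleophilic CH2 terminus bonds to the unsubstituted alkene carbon and the ketene acetal carbon to C–Cl, so after loss of HCl and methanol and desilylation the C8' hydroxyl lies peri to the carbonyl that is flanked by the remaining chlorine at C2'.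

Step 20
Reactants: 33 2-chloro-6,8-dihydroxy-7-methylnaphthalene-1,4-dione
Product: 34 2-chloro-6,8-bis(methoxymethoxy)-7-methylnaphthalene-1,4-dione
Conditions: MOMCl, iPr2NEt, CH2Cl2, 0 °C to reflux
Reagents that add atoms: chloromethyl methyl ether COCCl
Why: O-alkylation of both phenols with a reactive α-chloro ether; the hindered amine base does not displace the quinone chlorine, and MOM groups are later cleaved by the same acid as the ester.

Step 21
Reactants: 34 2-chloro-6,8-bis(methoxymethoxy)-7-methylnaphthalene-1,4-dione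
Product: 36 2-chloro-1,4-dimethoxy-6,8-bis(methoxymethoxy)-7-methylnaphthalene, via hydroquinone 35 (not isolated)
Conditions: Na2S2O4, THF/H2O, rt; then MeI, K2CO3, DMF, rt, argon
Reagents that add atoms: iodomethane CI
Why: Dithionite reduction of the quinone and double Williamson O-methylation store the quinone as an electron-rich 1,4-dimethoxyarene that allows substitution, metalation and C–N coupling.

Step 22
Reactants: 36 2-chloro-1,4-dimethoxy-6,8-bis(methoxymethoxy)-7-methylnaphthalene
Product: 37 5-bromo-2-chloro-1,4-dimethoxy-6,8-bis(methoxymethoxy)-7-methylnaphthalene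
Conditions: NBS, MeCN, 0 °C, dark
Reagents that add atoms: N-bromosuccinimide O=C1CCC(=O)N1Br
Why: Electrophilic aromatic bromination goes to C5', an α position activated ortho and para by two acetal oxygens, whereas C3' has only one ortho methoxy group and a deactivating chlorine next to it.

Step 23
Reactants: 37 5-bromo-2-chloro-1,4-dimethoxy-6,8-bis(methoxymethoxy)-7-methylnaphthalene
Product: 39 tert-butyl 6-chloro-5,8-dimethoxy-2,4-bis(methoxymethoxy)-3-methylnaphthalene-1-carboxylate (ester on C5'), via aryllithium 38 (not isolated)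
Conditions: n-BuLi, THF, -78 °C; Boc2O, -78 °C to rt
Reagents that add atoms: n-butyllithium [Li]CCCC (lithium stays in 38 only); di-tert-butyl dicarbonate CC(C)(C)OC(=O)OC(=O)OC(C)(C)C
Why: Halogen–lithium exchange at -78 °C takes bromine and leaves the aryl chloride, the aryllithium is stabilised by the neighbouring MOM oxygen, and its acylation with Boc2O gives the tert-butyl ester directly, with crowding preventing a second addition.

Step 24
Reactants: 39 tert-butyl 6-chloro-5,8-dimethoxy-2,4-bis(methoxymethoxy)-3-methylnaphthalene-1-carboxylate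
Product: 41 tert-butyl 6-amino-5,8-dimethoxy-2,4-bis(methoxymethoxy)-3-methylnaphthalene-1-carboxylate, via N-diphenylmethylidene arylamine 40 (not isolated)
Conditions: Ph2C=NH, Pd2(dba)3 (cat.), XPhos (cat.), Cs2CO3, toluene, 100 °C; then NH2OH·HCl, NaOAc, MeOH, rt
Reagents that add atoms: benzophenone imine N=C(c1ccccc1)c1ccccc1
Why: Buchwald–Hartwig amination of an aryl chloride with benzophenone imine as ammonia surrogate, followed by mild transimination with hydroxylamine, frees the arylamine without touching the MOM ethers or the tert-butyl ester.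

Step 25
Reactants: 27 (Z)-3-iodo-2-methylprop-2-enoic acid; 41 tert-butyl 6-amino-5,8-dimethoxy-2,4-bis(methoxymethoxy)-3-methylnaphthalene-1-carboxylate
Product: 43 tert-butyl 6-[(Z)-3-iodo-2-methylprop-2-enamido]-5,8-dimethoxy-2,4-bis(methoxymethoxy)-3-methylnaphthalene-1-carboxylate, via acid chloride 42 (not isolated)
Conditions: 27, 1-chloro-N,N,2-trimethylprop-1-en-1-amine, CH2Cl2, 0 °C; then 41, pyridine, 0 °C to rt
Reagents that add atoms: 1-chloro-N,N,2-trimethylprop-1-en-1-amine CC(C)=C(Cl)N(C)C (chlorine stays in 42 only)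
Why: Amide formation through an acid chloride made under neutral conditions keeps the Z geometry, and the electron-rich aminonaphthalene is a far better nucleophile than an aminoquinone would be.

Step 26
Reactants: 43 (Z)-iodomethacrylamide of the naphthalene
Product: 44 tert-butyl 5,8-dimethoxy-2,4-bis(methoxymethoxy)-3-methyl-6-[(Z)-2-methyl-3-(trimethylstannyl)prop-2-enamido]naphthalene-1-carboxylate
Conditions: (Me3Sn)2, Pd(PPh3)4 (cat.), toluene, 80 °C
Reagents that add atoms: hexamethylditin C[Sn](C)(C)[Sn](C)(C)C
Why: Palladium-catalysed stannylation of an alkenyl iodide with a distannane (oxidative addition to zerovalent palladium, transmetalation, reductive elimination) proceeds with retention of the Z geometry, and excess distannane suppresses homocoupling.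

Step 27
Reactants: 22 (4E)-C4 iodoalkene diol ketal; 44 (Z)-stannylmethacrylamide of the naphthalene
Product: 45 (2Z,4E)-dienamide with 1',4'-dimethoxy-6',8'-bis(methoxymethoxy)naphthalene C5' tert-butyl ester
Conditions: PdCl2(MeCN)2 (cat.), DMF, rt, dark
Reagents that add atoms: none
Why: Stille coupling of an E alkenyl iodide with a Z alkenylstannane forms C3–C4 at room temperature under neutral conditions with retention at both alkenes and tolerates the free C7 and C9 hydroxyl groups.

Step 28
Reactants: 45 (2Z,4E)-dienamide dimethoxynaphthalene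
Product: 46 (2Z,4E)-dienamide 1',4'-naphthoquinone with C6' and C8' MOM ethers and the C5' tert-butyl ester
Conditions: (NH4)2Ce(NO3)6, MeCN/H2O, 0 °C
Reagents that add atoms: water O
Why: Oxidative demethylation of a 1,4-dimethoxyarene to the quinone is fast at 0 °C, is compatible with dienamides and secondary alcohols, and can only occur in the C1'–C4' ring because the other ring has carbon at C5' para to O8'.

Step 29
Reactants: 46 protected rifsaliniketal
Product: 47 rifsaliniketal
Conditions: CF3CO2H/CH2Cl2/H2O, 0 °C to rt
Reagents that add atoms: none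
Why: Acidolysis removes both aryl MOM acetals and the tert-butyl ester in one operation; deprotection is done at the quinone level because the electron-poor ring resists the ipso protonation that leads to decarboxylation, water holds the released formaldehyde as its hydrate, and the bicyclic ketal is the thermodynamic sink under acid.

Compound list
1 | methacrolein | C=C(C)C=O | starting material
2 | isopropenylmagnesium bromide | C=C(C)[Mg]Br | starting material
3 | 2,4-dimethylpenta-1,4-dien-3-ol | C=C(C)C(O)C(C)=C | intermediate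
4 | 3-(tert-butyldimethylsilyloxy)-2,4-dimethylpenta-1,4-diene | C=C(C)C(O[Si](C)(C)C(C)(C)C)C(C)=C | intermediate
5 | bis(9-BBN) adduct of 4 (not isolated) | B1(C2CCCC1CCC2)C[C@@H](C)[C@@H](O[Si](C)(C)C(C)(C)C)[C@@H](C)CB1C2CCCC1CCC2 | intermediate
6 | meso anti,anti-3-(tert-butyldimethylsilyloxy)-2,4-dimethylpentane-1,5-diol | OC[C@@H](C)[C@@H](O[Si](C)(C)C(C)(C)C)[C@@H](C)CO | intermediate
7 | meso anti,anti-3-(tert-butyldimethylsilyloxy)-2,4-dimethylpentanedial (C7–C11) | O=C[C@@H](C)[C@@H](O[Si](C)(C)C(C)(C)C)[C@@H](C)C=O | intermediate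
8 | (E)-crotylboronic acid pinacol ester | C/C=C/CB1OC(C)(C)C(C)(C)O1 | starting material
9 | bis(pinacol borate) of 10 (not isolated) | C=C[C@H](C)[C@H](OB1OC(C)(C)C(C)(C)O1)[C@@H](C)[C@@H](O[Si](C)(C)C(C)(C)C)[C@@H](C)[C@H](OB1OC(C)(C)C(C)(C)O1)[C@H](C)C=C | intermediate
10 | meso C4–C14 heptad diene diol | C=C[C@H](C)[C@H](O)[C@@H](C)[C@@H](O[Si](C)(C)C(C)(C)C)[C@@H](C)[C@H](O)[C@H](C)C=C | intermediate
11 | meso tris-TBS diene | C=C[C@H](C)[C@H](O[Si](C)(C)C(C)(C)C)[C@@H](C)[C@@H](O[Si](C)(C)C(C)(C)C)[C@@H](C)[C@H](O[Si](C)(C)C(C)(C)C)[C@H](C)C=C | intermediate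
12 | meso C5/C13 dialdehyde (not isolated) | O=C[C@H](C)[C@H](O[Si](C)(C)C(C)(C)C)[C@@H](C)[C@@H](O[Si](C)(C)C(C)(C)C)[C@@H](C)[C@H](O[Si](C)(C)C(C)(C)C)[C@H](C)C=O | intermediate
13 | meso C5–C13 diol | OC[C@H](C)[C@H](O[Si](C)(C)C(C)(C)C)[C@@H](C)[C@@H](O[Si](C)(C)C(C)(C)C)[C@@H](C)[C@H](O[Si](C)(C)C(C)(C)C)[C@H](C)CO | intermediate
14 | C5 alcohol C13 acetate | OC[C@H](C)[C@H](O[Si](C)(C)C(C)(C)C)[C@@H](C)[C@@H](O[Si](C)(C)C(C)(C)C)[C@@H](C)[C@H](O[Si](C)(C)C(C)(C)C)[C@H](C)COC(C)=O | intermediate
15 | C5 aldehyde C13 acetate | O=C[C@H](C)[C@H](O[Si](C)(C)C(C)(C)C)[C@@H](C)[C@@H](O[Si](C)(C)C(C)(C)C)[C@@H](C)[C@H](O[Si](C)(C)C(C)(C)C)[C@H](C)COC(C)=O | intermediate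
16 | (4E)-C4 iodoalkene C13 acetate | I/C=C/[C@H](C)[C@H](O[Si](C)(C)C(C)(C)C)[C@@H](C)[C@@H](O[Si](C)(C)C(C)(C)C)[C@@H](C)[C@H](O[Si](C)(C)C(C)(C)C)[C@H](C)COC(C)=O | intermediate
17 | (4E)-C4 iodoalkene C13 alcohol | I/C=C/[C@H](C)[C@H](O[Si](C)(C)C(C)(C)C)[C@@H](C)[C@@H](O[Si](C)(C)C(C)(C)C)[C@@H](C)[C@H](O[Si](C)(C)C(C)(C)C)[C@H](C)CO | intermediate
18 | (4E)-C4 iodoalkene C13 aldehyde | I/C=C/[C@H](C)[C@H](O[Si](C)(C)C(C)(C)C)[C@@H](C)[C@@H](O[Si](C)(C)C(C)(C)C)[C@@H](C)[C@H](O[Si](C)(C)C(C)(C)C)[C@H](C)C=O | intermediate
19 | 2-(2-bromoethyl)-2-methyl-1,3-dioxolane | CC1(CCBr)OCCO1 | starting material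
20 | 2-(2-methyl-1,3-dioxolan-2-yl)ethylmagnesium bromide (not isolated) | CC1(CC[Mg]Br)OCCO1 | intermediate
21 | (13S)-C13 carbinol with C16 dioxolane | I/C=C/[C@H](C)[C@H](O[Si](C)(C)C(C)(C)C)[C@@H](C)[C@@H](O[Si](C)(C)C(C)(C)C)[C@@H](C)[C@H](O[Si](C)(C)C(C)(C)C)[C@H](C)[C@@H](O)CCC1(C)OCCO1 | intermediate
22 | (4E)-C4 iodoalkene C7,C9-diol bicyclic ketal | I/C=C/[C@H](C)[C@H](O)[C@@H](C)[C@@H](O)[C@@H](C)[C@@H]1O[C@@]2(C)CC[C@H](O2)[C@H]1C | intermediate
23 | propargyl alcohol | C#CCO | starting material
24 | methylmagnesium bromide | C[Mg]Br | starting material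
25 | (Z)-alkenylmagnesium alkoxide (not isolated) | C/C(=C/[Mg]Br)CO[Mg]Br | intermediate
26 | (Z)-3-iodo-2-methylprop-2-en-1-ol | C/C(=C/I)CO | intermediate
27 | (Z)-3-iodo-2-methylprop-2-enoic acid | C/C(=C/I)C(=O)O | intermediate
28 | methyl 2-methyl-3-oxobutanoate | COC(=O)C(C)C(C)=O | starting material
29 | methyl 2-methyl-3-(trimethylsilyloxy)but-2-enoate (E/Z mixture) | COC(=O)C(C)=C(C)O[Si](C)(C)C | intermediate
30 | 1-methoxy-2-methyl-1,3-bis(trimethylsilyloxy)buta-1,3-diene | COC(O[Si](C)(C)C)=C(C)C(=C)O[Si](C)(C)C | intermediate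
31 | 2,6-dichloro-1,4-benzoquinone | O=C1C=C(Cl)C(=O)C(Cl)=C1 | starting material
32 | Diels–Alder adduct (not isolated; relative configuration not defined) | O=C1C=C(Cl)C(=O)C2(Cl)C1CC(O[Si](C)(C)C)=C(C)C2(OC)O[Si](C)(C)C | intermediate
33 | 2-chloro-6,8-dihydroxy-7-methylnaphthalene-1,4-dione | O=C1C=C(Cl)C(=O)c2c1cc(O)c(C)c2O | intermediate
34 | 2-chloro-6,8-bis(methoxymethoxy)-7-methylnaphthalene-1,4-dione | O=C1C=C(Cl)C(=O)c2c1cc(OCOC)c(C)c2OCOC | intermediate
35 | 2-chloro-6,8-bis(methoxymethoxy)-7-methylnaphthalene-1,4-diol (not isolated) | Oc1cc(Cl)c(O)c2c1cc(OCOC)c(C)c2OCOC | intermediate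
36 | 2-chloro-1,4-dimethoxy-6,8-bis(methoxymethoxy)-7-methylnaphthalene | COc1cc(Cl)c(OC)c2c1cc(OCOC)c(C)c2OCOC | intermediate
37 | 5-bromo-2-chloro-1,4-dimethoxy-6,8-bis(methoxymethoxy)-7-methylnaphthalene | COc1cc(Cl)c(OC)c2c1c(Br)c(OCOC)c(C)c2OCOC | intermediate
38 | C5' aryllithium (not isolated) | COc1cc(Cl)c(OC)c2c1c([Li])c(OCOC)c(C)c2OCOC | intermediate
39 | tert-butyl 6-chloro-5,8-dimethoxy-2,4-bis(methoxymethoxy)-3-methylnaphthalene-1-carboxylate | COc1cc(Cl)c(OC)c2c1c(C(=O)OC(C)(C)C)c(OCOC)c(C)c2OCOC | intermediate
40 | N-diphenylmethylidene arylamine (not isolated) | COc1cc(N=C(c3ccccc3)c3ccccc3)c(OC)c2c1c(C(=O)OC(C)(C)C)c(OCOC)c(C)c2OCOC | intermediate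
41 | tert-butyl 6-amino-5,8-dimethoxy-2,4-bis(methoxymethoxy)-3-methylnaphthalene-1-carboxylate | COc1cc(N)c(OC)c2c1c(C(=O)OC(C)(C)C)c(OCOC)c(C)c2OCOC | intermediate
42 | (Z)-3-iodo-2-methylprop-2-enoyl chloride (not isolated) | C/C(=C/I)C(=O)Cl | intermediate
43 | (Z)-iodomethacrylamide of the naphthalene | C/C(=C/I)C(=O)Nc1cc(OC)c2c(C(=O)OC(C)(C)C)c(OCOC)c(C)c(OCOC)c2c1OC | intermediate
44 | (Z)-trimethylstannylmethacrylamide of the naphthalene | C/C(=C/[Sn](C)(C)C)C(=O)Nc1cc(OC)c2c(C(=O)OC(C)(C)C)c(OCOC)c(C)c(OCOC)c2c1OC | intermediate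
45 | (2Z,4E)-dienamide dimethoxynaphthalene | C/C(=C/C=C/[C@H](C)[C@H](O)[C@@H](C)[C@@H](O)[C@@H](C)[C@@H]1O[C@@]2(C)CC[C@H](O2)[C@H]1C)C(=O)Nc1cc(OC)c2c(C(=O)OC(C)(C)C)c(OCOC)c(C)c(OCOC)c2c1OC | intermediate
46 | protected rifsaliniketal (quinone, two MOM ethers, tert-butyl ester) | C/C(=C/C=C/[C@H](C)[C@H](O)[C@@H](C)[C@@H](O)[C@@H](C)[C@@H]1O[C@@]2(C)CC[C@H](O2)[C@H]1C)C(=O)NC1=CC(=O)c2c(C(=O)OC(C)(C)C)c(OCOC)c(C)c(OCOC)c2C1=O | intermediate
47 | rifsaliniketal (2Z,4E,6S,7S,8R,9R,10R,11S,12R,13S,16S) | C/C(=C/C=C/[C@H](C)[C@H](O)[C@@H](C)[C@@H](O)[C@@H](C)[C@@H]1O[C@@]2(C)CC[C@H](O2)[C@H]1C)C(=O)NC1=CC(=O)c2c(C(=O)O)c(O)c(C)c(O)c2C1=O | target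

Total step count: 29.
Longest linear sequence: 17 steps (steps 1–14, then 27–29).

Steps most likely to fail

Step 5. Substrate control by C8 and C10 alone may discriminate the aldehyde faces too weakly at one or both termini. The sequence may also stall after the first addition and drift into lactol formation. The fallback sets out from 7 and replaces allylboration by a two-directional Nozaki–Hiyama crotylation ((E)-crotyl bromide, CrCl2, THF, 0 °C). Crotylchromium reagents are anti-selective whatever the halide geometry, and their bulky ligand sphere strengthens Felkin–Anh induction by an α-methyl centre. They also react fast enough that the second formyl group is consumed before work-up. The detour comes back at 10 and makes no compound outside the list (entry F0).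

Step 8. Acyl transfer may be slow or poorly selective because the silyl ethers flank the reacting CH2OH groups, or the enzyme may prefer the other terminus. The fallback sets out from 13 and uses a covalent auxiliary instead of a catalyst. Monoesterification with one equivalent of (S)-O-methylmandelic acid (DCC, DMAP, CH2Cl2) gives two diastereomeric monoesters that are separated by chromatography. The unwanted monoester and any diester are saponified back to meso 13 and recycled. The C13 (S)-O-methylmandelate F1 is oxidised with Dess–Martin periodinane to the C5 aldehyde mandelate F2. This is converted by Takai olefination into the (4E)-iodoalkene mandelate F3. Treatment with iBu2AlH at -78 °C then releases the auxiliary, and the route comes back at 17.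

Step 13. The closed, basic Grignard addition may give only modest facial selectivity at C13, or it may enolise the aldehyde. The fallback sets out from 18 and uses an open, Lewis-acid-promoted transition state, in which Felkin–Anh and 1,3-anti induction reinforce each other most strongly. Tributyl(buta-2,3-dien-2-yl)stannane F4 is made in one step from commercial 1-bromobut-2-yne and the stannylcuprate from Bu3SnLi and CuBr·SMe2 by SN2' displacement. It adds to 18 with BF3·OEt2 in CH2Cl2 at -78 °C and gives the (13S)-homopropargylic alcohol F5. Aqueous HF in MeCN removes the three TBS groups to give the alkynyl tetraol F6. Catalytic PtCl2 in THF then cycloisomerises the alkynediol: O13 attacks C16 in a 5-endo-dig closure, and O11 adds to the resulting enol ether. The route comes back at 22.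

Further compounds
F0 | step 5 | none | none
F1 | step 8 | C5 alcohol C13 (S)-O-methylmandelate | OC[C@H](C)[C@H](O[Si](C)(C)C(C)(C)C)[C@@H](C)[C@@H](O[Si](C)(C)C(C)(C)C)[C@@H](C)[C@H](O[Si](C)(C)C(C)(C)C)[C@H](C)COC(=O)[C@@H](OC)c1ccccc1
F2 | step 8 | C5 aldehyde C13 (S)-O-methylmandelate | O=C[C@H](C)[C@H](O[Si](C)(C)C(C)(C)C)[C@@H](C)[C@@H](O[Si](C)(C)C(C)(C)C)[C@@H](C)[C@H](O[Si](C)(C)C(C)(C)C)[C@H](C)COC(=O)[C@@H](OC)c1ccccc1
F3 | step 8 | (4E)-C4 iodoalkene C13 (S)-O-methylmandelate | I/C=C/[C@H](C)[C@H](O[Si](C)(C)C(C)(C)C)[C@@H](C)[C@@H](O[Si](C)(C)C(C)(C)C)[C@@H](C)[C@H](O[Si](C)(C)C(C)(C)C)[C@H](C)COC(=O)[C@@H](OC)c1ccccc1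
F4 | step 13 | tributyl(buta-2,3-dien-2-yl)stannane | C=C=C(C)[Sn](CCCC)(CCCC)CCCC
F5 | step 13 | (13S)-homopropargylic alcohol, O7 O9 O11 as TBS ethers | I/C=C/[C@H](C)[C@H](O[Si](C)(C)C(C)(C)C)[C@@H](C)[C@@H](O[Si](C)(C)C(C)(C)C)[C@@H](C)[C@H](O[Si](C)(C)C(C)(C)C)[C@H](C)[C@@H](O)CC#CC
F6 | step 13 | alkynyl C7,C9,C11,C13-tetraol | I/C=C/[C@H](C)[C@H](O)[C@@H](C)[C@@H](O)[C@@H](C)[C@H](O)[C@H](C)[C@@H](O)CC#CC
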